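## The problem

Numbering used throughout: ring C1–C6 (C1 carries the chain, C2 the free hydroxyl, C3 the ring angelate, C4 the methyl C15 and, with C5, the ring epoxide, C6 is CH2); chain C7 (=C14H2), C8 (chain angelate), C9, C10–C11 (epoxide; C12 and C13 are the gem-methyls). β is the face of the C2 and C3 oxygens, α the face of the C1 chain and of the ring epoxide oxygen. In this numbering the target is 1R,2R,3R,4R,5R,8S,10R.

The target is a monocyclic sesquiterpenoid diester: a cyclohexane with five contiguous stereocentres (C1–C5), joined through the sp2 carbon C7 to a chain with two more (C8, C10). Inside the ring the centres can be relayed: C1 and C2 are trans, C2 and C3 cis, and the epoxide is anti to both ring oxygens, so C2 can set C3 and the C3 substituent can steer the epoxidation. C8 and C10 are insulated from the ring by C7 and C9 and need reagent control. The two ring oxygens are chemically alike, yet only O3 is acylated; they must be told apart before acylation, and a free cis hydroxy ester can shift its acyl group under base. Angelates isomerise to tiglates with base or nucleophilic catalysts, both epoxides are acid-labile, and the C8 ester is allylic, so these groups must come late and be followed only by buffered oxidants. The enabling feature is the array C2–C3–C4–C5: an oxygen at C3 that is allylic to a C4-substituted C4=C5 bond and cis to O2 is what an allyl cation spanning C3–C4–C5 leaves behind when it is caught at C3 by a group hanging from O2. Taking C4 out as a carbene carbon leaves a cyclopentene (C1, C2, C3, C5, C6) whose two stereocentres are those of an anti-aldol adduct.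

## Retrosynthesis

**36 ⇒ 35 ⇒ 34.** The last cuts are the O2 p-methoxybenzyl ether and the two C–O bonds of the chain epoxide. In 34 the C10=C11 bond is the only electron-rich trisubstituted alkene left, so a dioxirane should find it in the presence of C7=C14 and the angelate double bonds. Introducing this epoxide earlier would expose the most acid-sensitive group to every later step. C10 is remote from all other stereocentres, so the forward epoxidation must be catalyst-controlled. The final unmasking of O2 must be non-basic so that the C3 ester stays where it is.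

**34 ⇒ 31 + 32.** Both ester C–O bonds are cut together. This is possible only because O2 is blocked: O3 is axial and neopentyl-like, and selective esterification of it beside a free equatorial O2 has no reliable solution. Diol 31 is ten carbons smaller. The forward acylation with angelic acid 32 must not isomerise the Z-alkene.

**31 ⇒ 30 ⇒ 29 ⇒ 28 ⇒ 25 + 27.** The C7–C8 bond is cut to alkenyl triflate 25 and aldehyde 27. A C8–C9 cut (prenyl nucleophile on an enal) suffers from γ-attack, and building C8 onto a C7 ketone followed by methylenation would pass through a ketone with two epimerisable α-centres. The chosen coupling runs under neutral conditions but cannot be expected to control C8. The epimeric alcohols 28 are therefore converged on enone 29 and reduced under catalyst control to 30; desilylation then gives 31.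

**25 ⇒ 23 ⇒ 22 ⇒ 21 ⇒ 20.** The C7–O(triflate) bond and the C7–C14 bond are cut. Triflate 25 comes from the kinetic enolate of methyl ketone 23, and 23 from aldehyde 21 by methyl addition (22) and oxidation. The forward enolisation must stay on the methyl side, because the inner enolate could expel the C2 ether.

**20 ⇒ 19.** The ring epoxide C–O bonds are cut here, where 19 has a single alkene and a bulky β-silyl ether at C3 to push the peracid to the α face.

**19 ⇒ 18 ⇒ 17 ⇒ 16 ⇒ 15.** This block separates O2 from O3 and installs C15. In triol 15 the primary O7 and the secondary O2 form a trans-fused six-membered p-methoxybenzylidene acetal (16), so O3 is the one oxygen left for silylation (17). Regioselective reductive opening (18 ⇒ 19) then leaves the benzyl group on O2 and frees O7 for chain extension. The C4–C15 bond is cut to the alkenyl bromide (17 ⇒ 18). An O2/O3 acetonide would be shorter but leaves the two oxygens indistinguishable.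

**15 ⇒ 14 ⇒ 13.** Methanolysis retraces triol 15 to cyclic carbonate 14. The key cut removes the O3–C3 bond and contracts the ring: 14 comes from dibromobicyclo[3.1.0]hexane 13, in which C4 is the cyclopropane carbon bearing two bromines and O2 carries a tert-butyl carbonate. The forward reaction must ionise only the endo bromide and deliver oxygen to C3 only, on the β face. The surviving bromine at C4 is the handle for C15.

**13 ⇒ 11 + 12; 11 ⇒ 10 ⇒ 9.** The C3–C4 and C4–C5 bonds are cut to cyclopentene 11 and bromoform 12. Carbonate 11 comes from diol 9 by acylating first the primary hydroxyl (pivalate 10, a non-participating group at O7) and then the secondary one.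

**9 ⇒ 8 ⇒ 7 ⇒ 4 + 5; 4 ⇒ 1 + 2.** Diol 9 is the reduction product of imide 8. The C3=C5 alkene of 8 is cut by metathesis to diene 7. The C1–C2 bond of 7 is cut by an auxiliary-controlled anti-aldol reaction between imide 4 (from acid 1 and oxazolidinone 2) and cinnamaldehyde 5, which fixes C1 and C2 trans and absolute.

## Roads not taken

**Alternative 1:** the C4=C5 bond is cut, and triene A1, built on a carbohydrate-derived cis-dioxolane, is closed with (H2IMes)(PCy3)Cl2Ru=CHPh (second-generation Grubbs catalyst) to cyclohexene A2.
- Merits: the cis O2/O3 pair comes from the chiral pool, C15 is present from the start, and the acrylate delivers C7=C14 and C8 (as the ester carbon) in one piece. A2 is therefore much closer to the side chain than anything in the chosen plan, which spends five steps turning a CH2OH into the alkenyl triflate.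
- Weak points: C1 must be created in an open chain next to the dioxolane, where 1,2-induction in the C–C bond formation is uncertain. The ring closure must form a trisubstituted alkene from a hindered isopropenyl group. The acetonide leaves O2 and O3 equivalent and has to be removed with acid late, with no neighbouring oxygen to help differentiate them.
- Comparison: this road is shorter to the ring and to the chain. The chosen plan sets against it auxiliary control of C1/C2, tether control of C3, and an O7 hydroxyl that makes the O2/O3 distinction a matter of ring size.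

**Alternative 2:** the C1–C6 and C2–C3 bonds are cut. Diene A3 and dienophile A4 would combine under an N-protonated B-(o-tolyl) diphenylprolinol-derived oxazaborolidine (triflimide counter-ion) to give A5.
- Merits: one step makes the ring, three stereocentres (C1, C2, C3), the C4=C5 bond and C15. After Baeyer–Villiger oxidation of the acetyl group, O2 and O3 would carry different groups from the outset. On step count and on the O2/O3 problem this road is better than the chosen one.
- Weak points: the dienophile has two different acceptor groups, and which carbonyl binds the catalyst decides both regiochemistry and face. The silyloxydiene is sensitive to the strongly acidic cationic boron catalyst. The Baeyer–Villiger oxidation must be run beside the C4=C5 alkene, where epoxidation competes without a planned facial bias.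
- Comparison: the chosen plan offers three independent, well-understood stereocontrol elements (auxiliary, tether, shielding silyl ether) in place of one step that must succeed in regio-, endo- and enantioselectivity at once.

**Alternative 3:** the C3–C4 bond is cut. The (Z)-alkenyl iodide of A6 would add to its own aldehyde under CrCl2 (divalent chromium) with catalytic NiCl2 to give cyclohexenol A7.
- Merits: C15 is in place, the conditions are mild, and A7 has O3 free and O2 silylated, exactly the pattern the target needs. The chosen plan needs four operations to reach the same distinction.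
- Weak points: C3 is formed in the ring closure and its configuration rests on the facial bias of an α-silyloxy aldehyde, which must come out cis to O2. A6 needs C1 and C2 set in an open chain and a (Z)-2-iodoalkene. The isopropenyl group brings C8 as a methyl, so the chain would have to be grown by allylic functionalisation of C8 in competition with the allylic C15 methyl, with no control at C8.
- Comparison: in the chosen plan C3 is fixed by a tether that can only close cis, and the chain is joined at C7–C8 by a C–C coupling.

Key step: step 8

Remark: the sense of the magnesium-catalysed anti-aldol reaction is taken from the propionimide/benzaldehyde case, where the (S)-benzyl auxiliary gives the (2R,3S) adduct; the (R)-auxiliary is therefore used.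
Remark: cinnamaldehyde serves as a robust, non-polymerising stand-in for acrolein; its phenyl-bearing carbon leaves as styrene in the metathesis.

## Route

Step 1
Reactants: 1 pent-4-enoic acid; 2 (R)-4-benzyloxazolidin-2-one
Product: 4 (R)-4-benzyl-3-(pent-4-enoyl)oxazolidin-2-one, via mixed pivalic anhydride 3 (not isolated)
Conditions: t-BuCOCl, Et3N, THF, −20 °C; then 2, LiCl, −20 °C → rt
Reagents that add atoms: none
Why: N-acylation of an oxazolidinone through the mixed pivalic anhydride with LiCl activation is standard; no stereocentre is formed.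

Step 2
Reactants: 4 (R)-4-benzyl-3-(pent-4-enoyl)oxazolidin-2-one; 5 (E)-cinnamaldehyde
Product: 7 (R)-4-benzyl-3-[(2S,3S,4E)-3-hydroxy-5-phenyl-2-(prop-2-en-1-yl)pent-4-enoyl]oxazolidin-2-one, via trimethylsilyl ether 6 (not isolated)
Conditions: MgCl2 (10 mol%), Et3N, Me3SiCl, EtOAc, rt; then CF3CO2H, MeOH
Reagents that add atoms: none
Why: Magnesium-halide-catalysed direct anti-aldol reaction of an N-acyloxazolidinone, turned over by silylation of the aldolate; the auxiliary-chelated (Z)-enolate reacts through a boat transition state on the face away from benzyl, which from the (R)-auxiliary should set C1 and C2 (target numbering) as 2S,3S, i.e. anti.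

Step 3
Reactants: 7 the anti-aldol adduct
Product: 8 (R)-4-benzyl-3-[(1S,2S)-2-hydroxycyclopent-3-ene-1-carbonyl]oxazolidin-2-one
Conditions: (H2IMes)(PCy3)Cl2Ru=CHPh (second-generation Grubbs catalyst, 3 mol%), CH2Cl2, 40 °C
Reagents that add atoms: none
Why: Ring-closing metathesis starts at the terminal allyl group and closes onto the styryl alkene with loss of styrene; the stereocentres are untouched, so the anti relation becomes 1,2-trans on the cyclopentene.

Step 4
Reactants: 8 the cyclopentenol imide
Product: 9 (1S,5R)-5-(hydroxymethyl)cyclopent-2-en-1-ol (trans)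
Conditions: LiBH4, MeOH (1 equiv), THF, 0 °C
Reagents that add atoms: none
Why: Reductive cleavage of the exocyclic imide carbonyl by LiBH4 releases the auxiliary for reuse; the non-basic medium should leave C1 unchanged.

Step 5
Reactants: 9 the trans diol
Product: 10 [(1R,2S)-2-hydroxycyclopent-3-en-1-yl]methyl pivalate
Conditions: t-BuCOCl (1.05 equiv), pyridine, CH2Cl2, −20 → 0 °C
Reagents that add atoms: pivaloyl chloride CC(C)(C)C(=O)Cl
Why: Steric differentiation of primary from secondary hydroxyl; the pivalate is a non-participating, acid-stable group at O7 for the key step and later falls in the same methanolysis as the carbonate.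

Step 6
Reactants: 10 the primary pivalate
Product: 11 [(1R,2S)-2-(tert-butoxycarbonyloxy)cyclopent-3-en-1-yl]methyl pivalate
Conditions: Boc2O, 4-(dimethylamino)pyridine (0.2 equiv), CH2Cl2, rt
Reagents that add atoms: di-tert-butyl dicarbonate CC(C)(C)OC(=O)OC(=O)OC(C)(C)C
Why: Catalysed tert-butoxycarbonylation of the secondary allylic alcohol installs the internal oxygen nucleophile at O2.

Step 7
Reactants: 11 the cyclopentenyl tert-butyl carbonate; 12 bromoform
Product: 13 tert-butyl [6,6-dibromo-3α-(pivaloyloxymethyl)bicyclo[3.1.0]hexan-2β-yl] carbonate, cyclopropane on the α face (bicyclic C2 = target C2, C3 = target C1, C6 = target C4)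
Conditions: 12 (4 equiv), KOtBu (3 equiv, added in portions), pentane, −10 → 0 °C
Reagents that add atoms: none
Why: Dibromocarbene addition to a cis-disubstituted cyclopentene gives the cis-fused gem-dibromocyclopropane; attack anti to the allylic carbonate is expected, and the face is immaterial because both isomers open to the same cation in step 8.

Step 8
Reactants: 13 the gem-dibromocyclopropane
Product: 14 4-bromo-1α-(pivaloyloxymethyl)cyclohex-4-ene-2β,3β-diyl carbonate (cis-fused 1,3-dioxolan-2-one)
Conditions: AgBF4 (monovalent silver, 2 equiv), 2,6-di-tert-butyl-4-methylpyridine (1.5 equiv), 4 Å molecular sieves, ClCH2CH2Cl, 25 → 60 °C, dark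
Reagents that add atoms: none
Why: Silver pulls off the endo bromide while the C3–C5 bond opens in a disrotatory two-electron electrocyclic process, the known silver-promoted ring enlargement of ring-fused gem-dihalocyclopropanes with internal oxygen capture of the allyl cation. The six-membered carbocycle arises by this ring expansion, which inserts C4 between C3 and C5 and gives the 2-bromocyclohexenyl cation spanning C3–C4–C5. The carbonyl oxygen of the O2 carbonate then closes the dioxolanone ring in a 5-exo-trig attack on C3, and the resulting 2-tert-butoxydioxolanylium ion loses isobutene, the proton going to the hindered pyridine. The new stereocentre C3 is set by the tether, which can only close cis, so O3 lands on the face of O2. Chemoselectivity for the endo bromide follows from the rule that only the halide cis to the ring bonds can leave when a six-membered cis-allyl cation must result. Regioselectivity is secured by reach: C3 is the only terminus that gives a five-membered ring, whereas C5 would need a bridged one. The pivalate at O7 could only close a seven-membered ring and BF4− is non-nucleophilic, so no other nucleophile competes, and the pyridine base protects unreacted carbonate from the acid set free.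

Step 9
Reactants: 14 the cyclic carbonate pivalate
Product: 15 4-bromo-1α-(hydroxymethyl)cyclohex-4-ene-2β,3β-diol
Conditions: NaOMe (0.3 equiv), MeOH, 40 °C
Reagents that add atoms: none
Why: Base-catalysed transesterification removes the cyclic carbonate and the pivalate in one operation; the alkenyl bromide and the stereocentres are not affected.

Step 10
Reactants: 15 the bromo triol
Product: 16 O7,O2-(4-methoxybenzylidene) acetal of 15 (trans-fused 1,3-dioxane, aryl equatorial; 3β-hydroxyl free)
Conditions: 4-MeOC6H4CH(OMe)2 (1.1 equiv), camphor-10-sulfonic acid (5 mol%), CH2Cl2, rt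
Reagents that add atoms: 4-methoxybenzaldehyde dimethyl acetal COc1ccc(cc1)C(OC)OC
Why: Transacetalisation under equilibrium control; arylidene acetals prefer the chair 1,3-dioxane on the trans-diequatorial O7/O2 pair over a cis-fused dioxolane on O2/O3, as in 4,6-O-benzylidenation of pyranosides that also contain a cis-diol. The acetal carbon should settle with the aryl group equatorial.

Step 11
Reactants: 16 the benzylidene acetal
Product: 17 3β-O-(tert-butyldimethylsilyl) ether of 16
Conditions: t-BuMe2SiOTf, 2,6-lutidine, CH2Cl2, −78 → 0 °C
Reagents that add atoms: tert-butyldimethylsilyl triflate CC(C)(C)[Si](C)(C)OS(=O)(=O)C(F)(F)F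
Why: Silylation of the one remaining, hindered allylic hydroxyl; the bulky β-silyl ether later shields the β face of the C4=C5 alkene.

Step 12
Reactants: 17 the alkenyl bromide
Product: 18 the 4-methyl analogue of 17 (C15 in place of bromine)
Conditions: Me2Zn (2 equiv), PdCl2(dppf) [dppf = 1,1'-bis(diphenylphosphino)ferrocene] (5 mol%), 1,4-dioxane, 90 °C
Reagents that add atoms: dimethylzinc C[Zn]C
Why: Negishi coupling of an alkenyl bromide with dimethylzinc; it is preferred to bromine–lithium exchange because a 2-lithioallyl silyl ether could suffer silyl migration from oxygen to carbon.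

Step 13
Reactants: 18 the methylated acetal
Product: 19 1α-(hydroxymethyl)-2β-(4-methoxybenzyloxy)-3β-(tert-butyldimethylsilyloxy)-4-methylcyclohex-4-ene
Conditions: i-Bu2AlH (3 equiv), CH2Cl2, −78 → 0 °C
Reagents that add atoms: none
Why: Regioselective reductive opening of a p-methoxybenzylidene acetal: aluminium binds the less hindered primary oxygen, that C–O bond breaks, and hydride quenches the oxocarbenium ion, leaving the benzyl group on secondary O2 and freeing O7.

Step 14
Reactants: 19 the homoallylic primary alcohol
Product: 20 the 4α,5α-epoxide of 19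
Conditions: mCPBA, CH2Cl2, 0 °C
Reagents that add atoms: 3-chloroperbenzoic acid OOC(=O)c1cccc(Cl)c1
Why: Peracid epoxidation of the only alkene; the pseudoaxial β-silyl ether at C3 blocks the β face and the α-oriented C7 hydroxyl can hydrogen-bond the peracid, so oxygen should arrive on the α face and set C4 and C5 anti to the ring oxygens.

Step 15
Reactants: 20 the epoxy alcohol
Product: 21 the C7 aldehyde (1α-formyl compound)
Conditions: Dess–Martin periodinane, pyridine, CH2Cl2, 0 °C → rt
Reagents that add atoms: none
Why: Buffered Dess–Martin oxidation, chosen to keep the C1 configuration and to avoid β-elimination of the C2 ether.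

Step 16
Reactants: 21 the aldehyde
Product: 22 the 1α-(1-hydroxyethyl) compound (both C7 epimers)
Conditions: MeMgBr, THF, −78 °C
Reagents that add atoms: methylmagnesium bromide C[Mg]Br
Why: Grignard addition to the aldehyde at low temperature brings in C14; the epoxide is inert under these conditions and the C7 configuration is erased in the next step.

Step 17
Reactants: 22 the secondary alcohols
Product: 23 the 1α-acetyl compound (methyl ketone)
Conditions: Dess–Martin periodinane, pyridine, CH2Cl2, rt
Reagents that add atoms: none
Why: Dess–Martin oxidation; the acetyl group is equatorial and trans to O2, so there is no thermodynamic drive to epimerise C1.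

Step 18
Reactants: 23 the methyl ketone
Product: 25 the C7 alkenyl triflate [1α-(1-trifluoromethanesulfonyloxyethenyl) compound], via potassium enolate 24 (not isolated)
Conditions: KN(SiMe3)2 (1.1 equiv), THF, −78 °C; then N-(5-chloropyridin-2-yl)bis(trifluoromethanesulfonimide), −78 °C
Reagents that add atoms: N-(5-chloropyridin-2-yl)bis(trifluoromethanesulfonimide) FC(F)(F)S(=O)(=O)N(c1ccc(Cl)cn1)S(=O)(=O)C(F)(F)F
Why: Kinetic deprotonation of the methyl group by a hindered amide base and O-triflation at −78 °C with the reactive pyridyl triflimide; low temperature keeps the enolate from equilibrating to the inner isomer, which could expel the C2 ether.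

Step 19
Reactants: 26 4-methylpent-3-en-1-ol
Product: 27 4-methylpent-3-enal
Conditions: Dess–Martin periodinane, pyridine, CH2Cl2, 0 °C; used at once without chromatography
Reagents that add atoms: none
Why: Neutral oxidation of a homoallylic alcohol; immediate use limits isomerisation to the conjugated enal.

Step 20
Reactants: 25 the alkenyl triflate; 27 4-methylpent-3-enal
Product: 28 the C8 allylic alcohols (both C8 epimers; C7=C14 and C10=C11 in place)
Conditions: CrCl2 (divalent chromium, 4 equiv), NiCl2 (2 mol%), DMF, rt
Reagents that add atoms: none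
Why: Nozaki–Hiyama–Kishi coupling: nickel inserts into the alkenyl triflate, the alkenyl group passes to chromium and adds to the aldehyde; the neutral medium tolerates the epoxide, both ethers and the enolisable β,γ-unsaturated aldehyde. C8 is not controlled here.

Step 21
Reactants: 28 the epimeric allylic alcohols
Product: 29 the C8 ketone (cross-conjugated enone)
Conditions: Dess–Martin periodinane, pyridine, CH2Cl2, 0 °C
Reagents that add atoms: none
Why: Oxidation converges both epimers on one enone; buffered, cold conditions are meant to keep the C10=C11 bond from moving into conjugation.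

Step 22
Reactants: 29 the enone
Product: 30 the (8S)-allylic alcohol
Conditions: (R)-2-methyl-CBS-oxazaborolidine [(3aR)-1-methyl-3,3-diphenyltetrahydro-1H,3H-pyrrolo[1,2-c][1,3,2]oxazaborole] (0.5 equiv), catecholborane, toluene, −78 °C
Reagents that add atoms: none
Why: Corey–Bakshi–Shibata reduction; the α-branched alkenyl group acts as the large and the CH2 group as the small substituent, so the (R)-catalyst should deliver hydride to give 8S under reagent control.

Step 23
Reactants: 30 the (8S)-alcohol
Product: 31 the 3β,8-diol (O2 still p-methoxybenzylated)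
Conditions: Bu4NF, THF, 0 °C → rt
Reagents that add atoms: none
Why: Fluoride cleavage of the silyl ether; the epoxide carbon next to the freed oxygen is fully substituted, so epoxide migration by internal displacement is not expected.

Step 24
Reactants: 31 the 3β,8-diol; 32 angelic acid [(Z)-2-methylbut-2-enoic acid]
Product: 34 the 3,8-bis-angelate, via angelic trichlorobenzoic anhydride 33 (not isolated)
Conditions: 32 (5 equiv), 2,4,6-Cl3C6H2COCl, Et3N, toluene, rt; then 31, 75 °C (no 4-(dimethylamino)pyridine)
Reagents that add atoms: none
Why: Esterification through the 2,4,6-trichlorobenzoyl mixed anhydride (Yamaguchi-type) without a nucleophilic catalyst is the established way to make angelates without isomerisation to tiglates; with O2 blocked only O3 and O8 can react.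

Step 25
Reactants: 34 the bis-angelate
Product: 35 the (10R)-10,11-epoxide of 34
Conditions: D-fructose-derived Shi ketone (1,2:4,5-di-O-isopropylidene-β-D-erythro-2,3-hexodiulo-2,6-pyranose, 0.3 equiv), Oxone (2KHSO5·KHSO4·K2SO4), K2CO3, Bu4NHSO4 (cat.), MeCN–CH2(OMe)2–aq. Na2B4O7 buffer (pH ≈ 10.5), 0 °C
Reagents that add atoms: potassium peroxymonosulfate [K+].[O-]S(=O)(=O)OO
Why: Shi epoxidation; the chiral dioxirane attacks the most electron-rich alkene (trisubstituted C10=C11) through a spiro transition state, which for the D-fructose-derived ketone should give the 10R epoxide. The hindered 1,1-disubstituted C7=C14 bond and the electron-poor angelate alkenes are far less reactive.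

Step 26
Reactants: 35 the bis-epoxide p-methoxybenzyl ether
Product: 36 the target, CNP0296086.5
Conditions: DDQ (1.5 equiv), CH2Cl2–pH 7 phosphate buffer (10:1), 0 °C → rt
Reagents that add atoms: none
Why: Oxidative cleavage of the p-methoxybenzyl ether under buffered, near-neutral conditions spares epoxides, esters and alkenes and avoids base that could move the C3 angelate to O2.

## Compound list

1 | pent-4-enoic acid | C=CCCC(=O)O | starting material
2 | (R)-4-benzyloxazolidin-2-one | O=C1N[C@H](Cc2ccccc2)CO1 | starting material
3 | pent-4-enoic pivalic anhydride | C=CCCC(=O)OC(=O)C(C)(C)C | intermediate (not isolated)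
4 | (R)-4-benzyl-3-(pent-4-enoyl)oxazolidin-2-one | C=CCCC(=O)N1[C@H](Cc2ccccc2)COC1=O | intermediate
5 | (E)-cinnamaldehyde | O=C/C=C/c1ccccc1 | starting material
6 | trimethylsilyl ether of 7 | O=C(N1[C@H](Cc2ccccc2)COC1=O)[C@@H](CC=C)[C@@H](O[Si](C)(C)C)/C=C/c1ccccc1 | intermediate (not isolated)
7 | (R)-4-benzyl-3-[(2S,3S,4E)-3-hydroxy-5-phenyl-2-(prop-2-en-1-yl)pent-4-enoyl]oxazolidin-2-one | O=C(N1[C@H](Cc2ccccc2)COC1=O)[C@@H](CC=C)[C@@H](O)/C=C/c1ccccc1 | intermediate
8 | (R)-4-benzyl-3-[(1S,2S)-2-hydroxycyclopent-3-ene-1-carbonyl]oxazolidin-2-one | O=C(N1[C@H](Cc2ccccc2)COC1=O)[C@H]1CC=C[C@@H]1O | intermediate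
9 | (1S,5R)-5-(hydroxymethyl)cyclopent-2-en-1-ol | OC[C@H]1CC=C[C@@H]1O | intermediate
10 | [(1R,2S)-2-hydroxycyclopent-3-en-1-yl]methyl pivalate | CC(C)(C)C(=O)OC[C@H]1CC=C[C@@H]1O | intermediate
11 | [(1R,2S)-2-(tert-butoxycarbonyloxy)cyclopent-3-en-1-yl]methyl pivalate | CC(C)(C)C(=O)OC[C@H]1CC=C[C@@H]1OC(=O)OC(C)(C)C | intermediate
12 | bromoform | BrC(Br)Br | starting material
13 | tert-butyl [6,6-dibromo-3α-(pivaloyloxymethyl)bicyclo[3.1.0]hexan-2β-yl] carbonate, cyclopropane α | CC(C)(C)C(=O)OC[C@H]1C[C@@H]2[C@@H](C2(Br)Br)[C@@H]1OC(=O)OC(C)(C)C | intermediate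
14 | 4-bromo-1α-(pivaloyloxymethyl)cyclohex-4-ene-2β,3β-diyl carbonate | CC(C)(C)C(=O)OC[C@H]1CC=C(Br)[C@@H]2OC(=O)O[C@H]12 | intermediate
15 | 4-bromo-1α-(hydroxymethyl)cyclohex-4-ene-2β,3β-diol | OC[C@H]1CC=C(Br)[C@H](O)[C@@H]1O | intermediate
16 | O7,O2-(4-methoxybenzylidene) acetal of 15 (aryl equatorial) | COc1ccc(cc1)[C@@H]1OC[C@H]2CC=C(Br)[C@H](O)[C@@H]2O1 | intermediate
17 | 3β-O-tert-butyldimethylsilyl ether of 16 | COc1ccc(cc1)[C@@H]1OC[C@H]2CC=C(Br)[C@H](O[Si](C)(C)C(C)(C)C)[C@@H]2O1 | intermediate
18 | 4-methyl analogue of 17 | COc1ccc(cc1)[C@@H]1OC[C@H]2CC=C(C)[C@H](O[Si](C)(C)C(C)(C)C)[C@@H]2O1 | intermediate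
19 | 1α-(hydroxymethyl)-2β-(4-methoxybenzyloxy)-3β-(tert-butyldimethylsilyloxy)-4-methylcyclohex-4-ene | OC[C@H]1CC=C(C)[C@H](O[Si](C)(C)C(C)(C)C)[C@@H]1OCc1ccc(OC)cc1 | intermediate
20 | 4α,5α-epoxide of 19 | OC[C@H]1C[C@H]2O[C@@]2(C)[C@H](O[Si](C)(C)C(C)(C)C)[C@@H]1OCc1ccc(OC)cc1 | intermediate
21 | C7 aldehyde derived from 20 | O=C[C@H]1C[C@H]2O[C@@]2(C)[C@H](O[Si](C)(C)C(C)(C)C)[C@@H]1OCc1ccc(OC)cc1 | intermediate
22 | 1α-(1-hydroxyethyl) compound, both C7 epimers | CC(O)[C@H]1C[C@H]2O[C@@]2(C)[C@H](O[Si](C)(C)C(C)(C)C)[C@@H]1OCc1ccc(OC)cc1 | intermediate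
23 | 1α-acetyl compound (methyl ketone) | CC(=O)[C@H]1C[C@H]2O[C@@]2(C)[C@H](O[Si](C)(C)C(C)(C)C)[C@@H]1OCc1ccc(OC)cc1 | intermediate
24 | potassium enolate of 23 (terminal) | [K+].C=C([O-])[C@H]1C[C@H]2O[C@@]2(C)[C@H](O[Si](C)(C)C(C)(C)C)[C@@H]1OCc1ccc(OC)cc1 | intermediate (not isolated)
25 | C7 alkenyl triflate | C=C(OS(=O)(=O)C(F)(F)F)[C@H]1C[C@H]2O[C@@]2(C)[C@H](O[Si](C)(C)C(C)(C)C)[C@@H]1OCc1ccc(OC)cc1 | intermediate
26 | 4-methylpent-3-en-1-ol | CC(C)=CCCO | starting material
27 | 4-methylpent-3-enal | CC(C)=CCC=O | intermediate
28 | C8 allylic alcohols, both C8 epimers | C=C(C(O)CC=C(C)C)[C@H]1C[C@H]2O[C@@]2(C)[C@H](O[Si](C)(C)C(C)(C)C)[C@@H]1OCc1ccc(OC)cc1 | intermediate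
29 | C8 ketone (enone) | C=C(C(=O)CC=C(C)C)[C@H]1C[C@H]2O[C@@]2(C)[C@H](O[Si](C)(C)C(C)(C)C)[C@@H]1OCc1ccc(OC)cc1 | intermediate
30 | (8S)-allylic alcohol | C=C([C@H](CC=C(C)C)O)[C@H]1C[C@H]2O[C@@]2(C)[C@H](O[Si](C)(C)C(C)(C)C)[C@@H]1OCc1ccc(OC)cc1 | intermediate
31 | 3β,8-diol, 2β-O-(4-methoxybenzyl) | C=C([C@H](CC=C(C)C)O)[C@H]1C[C@H]2O[C@@]2(C)[C@H](O)[C@@H]1OCc1ccc(OC)cc1 | intermediate
32 | angelic acid, (Z)-2-methylbut-2-enoic acid | C/C=C(/C)C(=O)O | starting material
33 | angelic 2,4,6-trichlorobenzoic anhydride | C/C=C(/C)C(=O)OC(=O)c1c(Cl)cc(Cl)cc1Cl | intermediate (not isolated)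
34 | 3,8-bis-angelate, 2β-O-(4-methoxybenzyl) | C=C([C@H](CC=C(C)C)OC(=O)/C(C)=C\C)[C@H]1C[C@H]2O[C@@]2(C)[C@H](OC(=O)/C(C)=C\C)[C@@H]1OCc1ccc(OC)cc1 | intermediate
35 | (10R)-10,11-epoxide of 34 | C=C([C@H](C[C@H]1OC1(C)C)OC(=O)/C(C)=C\C)[C@H]1C[C@H]2O[C@@]2(C)[C@H](OC(=O)/C(C)=C\C)[C@@H]1OCc1ccc(OC)cc1 | intermediate
36 | CNP0296086.5 | C=C([C@H](C[C@H]1OC1(C)C)OC(=O)/C(C)=C\C)[C@H]1C[C@H]2O[C@@]2(C)[C@H](OC(=O)/C(C)=C\C)[C@@H]1O | target

## Step count and least certain steps

Total: 26 steps. Longest linear sequence: 25 steps (steps 1–18 and 20–26); step 19 is a one-step side branch.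

**Step 8 (key step).** The allyl cation is flanked by the electron-withdrawing carbonate and carries bromine, so ionisation may be slow. Forcing it risks acid-induced loss of the tert-butyl carbonate before capture, or proton loss from the cation to a bromodiene. Fallback, from 10 back to 14: the hydroxyl of 10 is carbamoylated with dimethylcarbamoyl chloride to the N,N-dimethylcarbamate F1, and dibromocarbene addition as in step 7 gives the dibromocyclopropane F2. On silver-promoted opening the more Lewis-basic carbamate oxygen, which has no acid-labile alkyl group, captures C3 as a cyclic iminium carbonate. Aqueous bicarbonate work-up hydrolyses this to 14 with loss of dimethylamine.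

**Step 7.** Alkoxide attack on the tert-butyl carbonate or the pivalate may compete with carbene formation, and the carbonate-deactivated alkene may add the carbene slowly. Fallback, from 10 back to 13: 10 is silylated to the triethylsilyl ether F3, which is base-stable and has a more electron-rich alkene. Dibromocarbene addition gives the dibromocyclopropane F4, mild acid removes the silyl group to give the alcohol F5, and tert-butoxycarbonylation as in step 6 gives 13.

**Step 10.** Acetalisation may partly take the cis O2/O3 pair (five-membered acetal) or go on to a bis-acetal, which would blur the O2/O3 distinction. Fallback, from 15 back to 19: the primary hydroxyl of 15 is pivaloylated to the diol pivalate F6. Its dibutylstannylene acetal is alkylated with 4-methoxybenzyl chloride at the equatorial O2 to give the 2β-(4-methoxybenzyl) ether F7. Silylation of O3 gives F8, Negishi methylation as in step 12 gives F9, and i-Bu2AlH removes the pivalate to give 19.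

**Step 22.** Facial discrimination may be poor if the two ketone substituents differ too little in effective size, and the Lewis acid may move the β,γ-alkene into conjugation. Fallback, from 28 back to 30: the epimers of 28 are separated and the 8S epimer is 30 itself. The (8R)-alcohol F10 is inverted by a Mitsunobu reaction with 4-nitrobenzoic acid to the (8S)-4-nitrobenzoate F11, and methanolysis of F11 gives 30.

**Step 24.** The axial O3, next to the fully substituted C4, may acylate slowly, and prolonged heating risks angelate-to-tiglate isomerisation. Fallback, from 31 back to 34: both hydroxyls are esterified with the unhindered 2-[bis(2,2,2-trifluoroethoxy)phosphoryl]propanoic acid (carbodiimide coupling) to give the bis-phosphonopropanoate F12. A Still–Gennari olefination with acetaldehyde (KN(SiMe3)2, 18-crown-6, −78 °C) then builds both (Z)-2-methylbut-2-enoates in place and gives 34.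

## Further compounds

F1 | step 8 | [(1R,2S)-2-(dimethylcarbamoyloxy)cyclopent-3-en-1-yl]methyl pivalate | CC(C)(C)C(=O)OC[C@H]1CC=C[C@@H]1OC(=O)N(C)C
F2 | step 8 | 6,6-dibromo-3α-(pivaloyloxymethyl)bicyclo[3.1.0]hexan-2β-yl dimethylcarbamate, cyclopropane α | CC(C)(C)C(=O)OC[C@H]1C[C@@H]2[C@@H](C2(Br)Br)[C@@H]1OC(=O)N(C)C
F3 | step 7 | [(1R,2S)-2-(triethylsilyloxy)cyclopent-3-en-1-yl]methyl pivalate | CC(C)(C)C(=O)OC[C@H]1CC=C[C@@H]1O[Si](CC)(CC)CC
F4 | step 7 | [6,6-dibromo-2β-(triethylsilyloxy)bicyclo[3.1.0]hexan-3α-yl]methyl pivalate, cyclopropane α | CC(C)(C)C(=O)OC[C@H]1C[C@@H]2[C@@H](C2(Br)Br)[C@@H]1O[Si](CC)(CC)CC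
F5 | step 7 | [6,6-dibromo-2β-hydroxybicyclo[3.1.0]hexan-3α-yl]methyl pivalate, cyclopropane α | CC(C)(C)C(=O)OC[C@H]1C[C@@H]2[C@@H](C2(Br)Br)[C@@H]1O
F6 | step 10 | 4-bromo-1α-(pivaloyloxymethyl)cyclohex-4-ene-2β,3β-diol | CC(C)(C)C(=O)OC[C@H]1CC=C(Br)[C@H](O)[C@@H]1O
F7 | step 10 | 4-bromo-2β-(4-methoxybenzyloxy)-1α-(pivaloyloxymethyl)cyclohex-4-en-3β-ol | CC(C)(C)C(=O)OC[C@H]1CC=C(Br)[C@H](O)[C@@H]1OCc1ccc(OC)cc1
F8 | step 10 | 3β-O-tert-butyldimethylsilyl ether of F7 | CC(C)(C)C(=O)OC[C@H]1CC=C(Br)[C@H](O[Si](C)(C)C(C)(C)C)[C@@H]1OCc1ccc(OC)cc1
F9 | step 10 | 4-methyl analogue of F8 | CC(C)(C)C(=O)OC[C@H]1CC=C(C)[C@H](O[Si](C)(C)C(C)(C)C)[C@@H]1OCc1ccc(OC)cc1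
F10 | step 22 | (8R)-allylic alcohol, C8 epimer of 30 | C=C([C@@H](CC=C(C)C)O)[C@H]1C[C@H]2O[C@@]2(C)[C@H](O[Si](C)(C)C(C)(C)C)[C@@H]1OCc1ccc(OC)cc1
F11 | step 22 | (8S)-4-nitrobenzoate of 30 | C=C([C@H](CC=C(C)C)OC(=O)c1ccc(cc1)[N+](=O)[O-])[C@H]1C[C@H]2O[C@@]2(C)[C@H](O[Si](C)(C)C(C)(C)C)[C@@H]1OCc1ccc(OC)cc1
F12 | step 24 | 3,8-bis{2-[bis(2,2,2-trifluoroethoxy)phosphoryl]propanoate} of 31 | C=C([C@H](CC=C(C)C)OC(=O)C(C)P(=O)(OCC(F)(F)F)OCC(F)(F)F)[C@H]1C[C@H]2O[C@@]2(C)[C@H](OC(=O)C(C)P(=O)(OCC(F)(F)F)OCC(F)(F)F)[C@@H]1OCc1ccc(OC)cc1
A1 | alternative 1 | methyl 2-methylidene-3-[2,2-dimethyl-5-(prop-1-en-2-yl)-1,3-dioxolan-4-yl]hex-5-enoate (cis-dioxolane triene) | C=CC[C@H](C(=C)C(=O)OC)[C@H]1OC(C)(C)O[C@H]1C(C)=C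
A2 | alternative 1 | methyl 2-(5,6-isopropylidenedioxy-4-methylcyclohex-3-en-1-yl)acrylate | C=C(C(=O)OC)[C@H]1CC=C(C)[C@@H]2OC(C)(C)O[C@H]12
A3 | alternative 2 | (E)-1-(tert-butyldimethylsilyloxy)-2-methylbuta-1,3-diene | C=C/C(C)=C/O[Si](C)(C)C(C)(C)C
A4 | alternative 2 | methyl (E)-4-oxopent-2-enoate | CC(=O)/C=C/C(=O)OC
A5 | alternative 2 | methyl 6-acetyl-5-(tert-butyldimethylsilyloxy)-4-methylcyclohex-3-ene-1-carboxylate (1,6-trans, 5,6-cis) | COC(=O)[C@H]1CC=C(C)[C@H](O[Si](C)(C)C(C)(C)C)[C@@H]1C(C)=O
A6 | alternative 3 | (Z)-2-(tert-butyldimethylsilyloxy)-6-iodo-3-(prop-1-en-2-yl)hept-5-enal | C=C(C)[C@@H](C/C=C(/C)I)[C@@H](O[Si](C)(C)C(C)(C)C)C=O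
A7 | alternative 3 | 6-(tert-butyldimethylsilyloxy)-2-methyl-5-(prop-1-en-2-yl)cyclohex-2-en-1-ol | C=C(C)[C@H]1CC=C(C)[C@H](O)[C@@H]1O[Si](C)(C)C(C)(C)C
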